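## Retrosynthetic overview

1. Target (H-bonded enol of a 2-cinnamoyl ketone) ⇐ oxidation of a β-hydroxy ketone ⇐ intermolecular aldol addition of the lithium α′-enolate of methyl (S)-1,2,3-trimethoxy-4-oxocyclopent-2-ene-1-carboxylate to (E)-cinnamaldehyde (key C–C bond).
2. That vinylogous ester ⇐ methoxide addition–elimination on a β-bromo-α-methoxy enone ⇐ bromination of the α-methoxy enone; this fixes OMe at C2 and C=O at C4 without ambiguity.
3. α-Methoxy enone ⇐ Stork–Danheiser transposition of the regioisomeric vinylogous ester that has the quaternary carbon next to C=O.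
4. Quaternary C(OMe)(CO2R) centre ⇐ O-methylation ⇐ catalytic enantioselective α-hydroxylation of a cyclic β-keto tert-butyl ester ⇐ α′-acylation of 2,3-dimethoxycyclopent-2-enone.
5. The only ring is the five-membered carbocycle, bought intact as cyclopentane-1,3-dione; no ring is formed.

Assumption 1: the facial sense of the Ni(II)–DBFOX hydroxylation is taken by analogy with tert-butyl 1-oxoindane-2-carboxylate; the (R,R)-ligand is written for the (S)-alcohol, and the antipodal ligand is used if the first run gives the (R)-alcohol.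

Assumption 2: the target is the chelated (Z)-enol tautomer that the 2-cinnamoyl ketone adopts spontaneously.

## Route

Step 1
Reactants: 1 cyclopentane-1,3-dione
Product: 2 2-diazocyclopentane-1,3-dione
Conditions: p-ABSA, Et3N, MeCN, 0 °C → rt
Reagents that add atoms: 4-acetamidobenzenesulfonyl azide (p-ABSA), CC(=O)Nc1ccc(cc1)S(=O)(=O)N=[N+]=[N-]
Why: Regitz diazo transfer; the enolate of the acidic 1,3-dione captures the terminal azide nitrogen and expels the sulfonamide.

Step 2
Reactants: 2 2-diazocyclopentane-1,3-dione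
Product: 3 2-methoxycyclopentane-1,3-dione (enol form 3-hydroxy-2-methoxycyclopent-2-en-1-one)
Conditions: Rh2(OAc)4 (1 mol %), MeOH (excess), ClCH2CH2Cl, 70 °C
Reagents that add atoms: methanol, CO
Why: Rh(II)-carbenoid O–H insertion into methanol; acceptor/acceptor carbenoids of cyclic 1,3-diones insert into alcohols and the product settles as the enol.

Step 3
Reactants: 3 2-methoxycyclopentane-1,3-dione
Product: 4 2,3-dimethoxycyclopent-2-en-1-one
Conditions: TMSCHN2, MeOH–PhMe, 0 °C → rt
Reagents that add atoms: (trimethylsilyl)diazomethane, C[Si](C)(C)C=[N+]=[N-]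
Why: O-methylation of a vinylogous acid with TMSCHN2; the dione is symmetric, so only one enol ether can form.

Step 4
Reactants: 4 2,3-dimethoxycyclopent-2-en-1-one
Product: 6 tert-butyl 3,4-dimethoxy-2-oxocyclopent-3-ene-1-carboxylate (racemic), via lithium enolate 5 (not isolated)
Conditions: LDA (2.2 equiv), THF, −78 °C; Boc2O, −78 → −40 °C; aq NH4Cl
Reagents that add atoms: di-tert-butyl dicarbonate, CC(C)(C)OC(=O)OC(=O)OC(C)(C)C
Why: Kinetic α′-deprotonation of the vinylogous ester (Stork–Danheiser enolate) and Claisen-type C-acylation by Boc2O; the second equivalent of base takes up the more acidic β-keto ester.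

Step 5
Reactants: 6 tert-butyl 3,4-dimethoxy-2-oxocyclopent-3-ene-1-carboxylate
Product: 7 tert-butyl (S)-1-hydroxy-3,4-dimethoxy-2-oxocyclopent-3-ene-1-carboxylate
Conditions: Ni(ClO4)2·6H2O (10 mol %), (R,R)-DBFOX/Ph (11 mol %), (±)-trans-2-(phenylsulfonyl)-3-phenyloxaziridine (1.2 equiv), 4 Å MS, CH2Cl2, rt
Reagents that add atoms: (±)-trans-2-(phenylsulfonyl)-3-phenyloxaziridine, O=S(=O)(c1ccccc1)N1OC1c1ccccc1
Why: Catalytic enantioselective electrophilic α-hydroxylation (Davis oxidation): the β-keto ester binds Ni(II) as a two-point chelated enolate, a ligand phenyl blocks one face, and oxygen transfer to the open face sets the quaternary C1 as (S).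

Step 6
Reactants: 7 tert-butyl (S)-1-hydroxy-3,4-dimethoxy-2-oxocyclopent-3-ene-1-carboxylate
Product: 8 tert-butyl (S)-1,3,4-trimethoxy-2-oxocyclopent-3-ene-1-carboxylate
Conditions: MeI (excess), Ag2O, 4 Å MS, MeCN, 40 °C, dark
Reagents that add atoms: iodomethane, CI
Why: Purdie methylation alkylates the acidic tertiary α-hydroxy group under near-neutral conditions, avoiding α-ketol and retro-Claisen pathways of a free alkoxide; C1 is quaternary and cannot epimerise.

Step 7
Reactants: 8 tert-butyl (S)-1,3,4-trimethoxy-2-oxocyclopent-3-ene-1-carboxylate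
Product: 9 tert-butyl (1S,2RS)-2-hydroxy-1,3,4-trimethoxycyclopent-3-ene-1-carboxylate (used crude)
Conditions: NaBH4, CeCl3·7H2O, MeOH, −40 → 0 °C
Reagents that add atoms: none
Why: Luche reduction adds hydride 1,2 to the vinylogous-ester carbonyl and spares the tert-butyl ester; the new carbinol centre is destroyed in step 8, so its configuration does not matter.

Step 8
Reactants: 9 tert-butyl (1S,2RS)-2-hydroxy-1,3,4-trimethoxycyclopent-3-ene-1-carboxylate
Product: 11 (S)-1,3-dimethoxy-4-oxocyclopent-2-ene-1-carboxylic acid, via tert-butyl ester enone 10 (not isolated)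
Conditions: TFA–CH2Cl2–H2O (10:10:1), 0 °C → rt
Reagents that add atoms: water, O
Why: Stork–Danheiser transposition: the vinylogous hemiacetal ionises to a methoxyallyl cation, water adds at the methoxy-bearing terminus and methanol leaves, placing C=O next to CH2; TFA then cleaves the tert-butyl ester by E1 loss of isobutene.

Step 9
Reactants: 11 (S)-1,3-dimethoxy-4-oxocyclopent-2-ene-1-carboxylic acid
Product: 12 methyl (S)-1,3-dimethoxy-4-oxocyclopent-2-ene-1-carboxylate
Conditions: TMSCHN2, MeOH–PhMe, 0 °C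
Reagents that add atoms: (trimethylsilyl)diazomethane, C[Si](C)(C)C=[N+]=[N-]
Why: Esterification of the acid with TMSCHN2 is fast and neutral at 0 °C, so the enone and the quaternary centre are untouched.

Step 10
Reactants: 12 methyl (S)-1,3-dimethoxy-4-oxocyclopent-2-ene-1-carboxylate
Product: 14 methyl (R)-2-bromo-1,3-dimethoxy-4-oxocyclopent-2-ene-1-carboxylate, via vicinal dibromide 13 (not isolated)
Conditions: Br2 (1.05 equiv), CH2Cl2, 0 °C; then Et3N, 0 °C → rt
Reagents that add atoms: bromine, BrBr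
Why: Electrophilic bromine addition to the enol-ether C=C followed by dehydrobromination; C3 carries no hydrogen, so only the 2-bromo enone can form (the descriptor changes to R only because Br raises the CIP rank of C2).

Step 11
Reactants: 14 methyl (R)-2-bromo-1,3-dimethoxy-4-oxocyclopent-2-ene-1-carboxylate
Product: 15 methyl (S)-1,2,3-trimethoxy-4-oxocyclopent-2-ene-1-carboxylate
Conditions: NaOMe (1.1 equiv), MeOH, 0 °C → rt
Reagents that add atoms: sodium methoxide, [Na+].[O-]C
Why: Nucleophilic vinylic substitution (addition–elimination) of the β-bromo enone by methoxide puts OMe at C2 and keeps C4 as the ketone, a regiochemistry that O-methylation of the 1,3-dione could not guarantee.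

Step 12
Reactants: 15 methyl (S)-1,2,3-trimethoxy-4-oxocyclopent-2-ene-1-carboxylate; 16 (E)-cinnamaldehyde
Product: 18 methyl (1S)-5-[(2E)-1-hydroxy-3-phenylprop-2-en-1-yl]-1,2,3-trimethoxy-4-oxocyclopent-2-ene-1-carboxylate (diastereomer mixture), via lithium enolate 17 (not isolated)
Conditions: LDA (1.1 equiv), THF, −78 °C; 16, −78 °C; sat. aq NH4Cl at −78 °C
Reagents that add atoms: none
Why: Directed aldol addition: LDA can deprotonate only C5 because C1 is quaternary, and the lithium enolate adds 1,2 to the enal at −78 °C, where β-loss of the C1 methoxide is slow; both new stereocentres are erased in step 13.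

Step 13
Reactants: 18 methyl (1S)-5-[(2E)-1-hydroxy-3-phenylprop-2-en-1-yl]-1,2,3-trimethoxy-4-oxocyclopent-2-ene-1-carboxylate
Product: 20 methyl (1S,5Z)-5-[(2E)-1-hydroxy-3-phenylprop-2-en-1-ylidene]-1,2,3-trimethoxy-4-oxocyclopent-2-ene-1-carboxylate (CNP0305038.1), via β-diketone tautomer 19 (not isolated)
Conditions: Dess–Martin periodinane (1.1 equiv), NaHCO3, CH2Cl2, 0 °C → rt
Reagents that add atoms: none
Why: Dess–Martin oxidation of the allylic β-hydroxy ketone gives the β-diketone, which enolises to the hydrogen-bonded (Z)-enol; the (E)-styryl geometry comes from cinnamaldehyde and C1 is untouched.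

## Compound list

1 | cyclopentane-1,3-dione | O=C1CCC(=O)C1 | starting material
2 | 2-diazocyclopentane-1,3-dione | [N-]=[N+]=C1C(=O)CCC1=O | intermediate
3 | 2-methoxycyclopentane-1,3-dione (enol form) | COC1=C(O)CCC1=O | intermediate
4 | 2,3-dimethoxycyclopent-2-en-1-one | COC1=C(OC)C(=O)CC1 | intermediate
5 | lithium 4,5-dimethoxycyclopenta-1,4-dien-1-olate | [Li+].[O-]C1=CCC(OC)=C1OC | intermediate
6 | tert-butyl 3,4-dimethoxy-2-oxocyclopent-3-ene-1-carboxylate (racemic) | CC(C)(C)OC(=O)C1CC(OC)=C(OC)C1=O | intermediate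
7 | tert-butyl (S)-1-hydroxy-3,4-dimethoxy-2-oxocyclopent-3-ene-1-carboxylate | CC(C)(C)OC(=O)[C@@]1(O)C(=O)C(OC)=C(OC)C1 | intermediate
8 | tert-butyl (S)-1,3,4-trimethoxy-2-oxocyclopent-3-ene-1-carboxylate | CC(C)(C)OC(=O)[C@@]1(OC)C(=O)C(OC)=C(OC)C1 | intermediate
9 | tert-butyl (1S,2RS)-2-hydroxy-1,3,4-trimethoxycyclopent-3-ene-1-carboxylate | CC(C)(C)OC(=O)[C@@]1(OC)C(O)C(OC)=C(OC)C1 | intermediate
10 | tert-butyl (S)-1,3-dimethoxy-4-oxocyclopent-2-ene-1-carboxylate | CC(C)(C)OC(=O)[C@@]1(OC)C=C(OC)C(=O)C1 | intermediate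
11 | (S)-1,3-dimethoxy-4-oxocyclopent-2-ene-1-carboxylic acid | OC(=O)[C@@]1(OC)C=C(OC)C(=O)C1 | intermediate
12 | methyl (S)-1,3-dimethoxy-4-oxocyclopent-2-ene-1-carboxylate | COC(=O)[C@@]1(OC)C=C(OC)C(=O)C1 | intermediate
13 | methyl (1R)-2,3-dibromo-1,3-dimethoxy-4-oxocyclopentane-1-carboxylate (mixture at C2/C3) | COC(=O)[C@@]1(OC)C(Br)C(Br)(OC)C(=O)C1 | intermediate
14 | methyl (R)-2-bromo-1,3-dimethoxy-4-oxocyclopent-2-ene-1-carboxylate | COC(=O)[C@@]1(OC)C(Br)=C(OC)C(=O)C1 | intermediate
15 | methyl (S)-1,2,3-trimethoxy-4-oxocyclopent-2-ene-1-carboxylate | COC(=O)[C@@]1(OC)C(OC)=C(OC)C(=O)C1 | intermediate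
16 | (E)-cinnamaldehyde | O=C/C=C/c1ccccc1 | starting material
17 | lithium (3S)-3,4,5-trimethoxy-3-(methoxycarbonyl)cyclopenta-1,4-dien-1-olate | COC(=O)[C@@]1(OC)C(OC)=C(OC)C([O-])=C1.[Li+] | intermediate
18 | methyl (1S)-5-[(2E)-1-hydroxy-3-phenylprop-2-en-1-yl]-1,2,3-trimethoxy-4-oxocyclopent-2-ene-1-carboxylate (diastereomer mixture) | COC(=O)[C@@]1(OC)C(OC)=C(OC)C(=O)C1C(O)/C=C/c1ccccc1 | intermediate
19 | methyl (1S)-1,2,3-trimethoxy-4-oxo-5-[(2E)-3-phenylprop-2-enoyl]cyclopent-2-ene-1-carboxylate | COC(=O)[C@@]1(OC)C(OC)=C(OC)C(=O)C1C(=O)/C=C/c1ccccc1 | intermediate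
20 | methyl (1S,5Z)-5-[(2E)-1-hydroxy-3-phenylprop-2-en-1-ylidene]-1,2,3-trimethoxy-4-oxocyclopent-2-ene-1-carboxylate | COC(=O)[C@@]1(OC)C(OC)=C(OC)C(=O)/C1=C(O)/C=C/c1ccccc1 | target

## Step count and risks

Total steps: 13. Longest linear sequence: 13 steps (from 1; cinnamaldehyde 16 enters at step 12).

Three steps most likely to fail:

**Step 5 (enantioselective hydroxylation; ee and sense untested on a vinylogous-ester β-keto ester).** The fallback sets the stereocentre by resolution instead of catalysis. It sets out from 6: hydroxylation with the same oxaziridine and catalytic K2CO3 but no chiral ligand gives racemic tert-butyl 1-hydroxy-3,4-dimethoxy-2-oxocyclopent-3-ene-1-carboxylate F1. Preparative chiral SFC separates the enantiomers, and the (S)-enantiomer is 7, where the fallback comes back to the route.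

**Step 6 (O-methylation of a hindered tertiary alcohol flanked by a ketone and an ester).** The fallback postpones the methylation until after the transposition, where the alcohol is no longer next to a ketone. It sets out from 7:
- Luche reduction gives tert-butyl (1S,2RS)-1,2-dihydroxy-3,4-dimethoxycyclopent-3-ene-1-carboxylate F2.
- Aqueous TFA converts it, through tert-butyl (S)-1-hydroxy-3-methoxy-4-oxocyclopent-2-ene-1-carboxylate F3, into (S)-1-hydroxy-3-methoxy-4-oxocyclopent-2-ene-1-carboxylic acid F4.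
- TMSCHN2 gives methyl (S)-1-hydroxy-3-methoxy-4-oxocyclopent-2-ene-1-carboxylate F5.
- MeOTf with 2,6-di-tert-butyl-4-methylpyridine (non-basic, so no retro-aldol racemisation) methylates the tertiary alcohol, and the fallback comes back at 12.

**Step 10 (bromination of the α-methoxy enone next to an electron-poor quaternary carbon; step 11 may also erode ee by reversible loss of the C1 methoxide).** The fallback transposes the vinylogous ester with retention of the C2 oxygen and bypasses steps 7–11. It sets out from 8: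
- Me3OBF4 in CH2Cl2 methylates the carbonyl oxygen to give the trimethoxyallyl cation salt (4S)-4-(tert-butoxycarbonyl)-1,2,3,4-tetramethoxycyclopent-2-en-1-ylium tetrafluoroborate F6.
- Cold aqueous NaHCO3 should add water at the unhindered terminus (next to CH2) rather than at the one next to the quaternary carbon; loss of methanol gives tert-butyl (S)-1,2,3-trimethoxy-4-oxocyclopent-2-ene-1-carboxylate F7.
- TFA gives (S)-1,2,3-trimethoxy-4-oxocyclopent-2-ene-1-carboxylic acid F8, and TMSCHN2 brings the fallback back at 15.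

## Further compounds

F1 | step 5 | racemic tert-butyl 1-hydroxy-3,4-dimethoxy-2-oxocyclopent-3-ene-1-carboxylate | CC(C)(C)OC(=O)C1(O)CC(OC)=C(OC)C1=O
F2 | step 6 | tert-butyl (1S,2RS)-1,2-dihydroxy-3,4-dimethoxycyclopent-3-ene-1-carboxylate | CC(C)(C)OC(=O)[C@@]1(O)C(O)C(OC)=C(OC)C1
F3 | step 6 | tert-butyl (S)-1-hydroxy-3-methoxy-4-oxocyclopent-2-ene-1-carboxylate | CC(C)(C)OC(=O)[C@@]1(O)C=C(OC)C(=O)C1
F4 | step 6 | (S)-1-hydroxy-3-methoxy-4-oxocyclopent-2-ene-1-carboxylic acid | OC(=O)[C@@]1(O)C=C(OC)C(=O)C1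
F5 | step 6 | methyl (S)-1-hydroxy-3-methoxy-4-oxocyclopent-2-ene-1-carboxylate | COC(=O)[C@@]1(O)C=C(OC)C(=O)C1
F6 | step 10 | (4S)-4-(tert-butoxycarbonyl)-1,2,3,4-tetramethoxycyclopent-2-en-1-ylium tetrafluoroborate | CC(C)(C)OC(=O)[C@@]1(OC)C(OC)=C(OC)C(=[O+]C)C1.F[B-](F)(F)F
F7 | step 10 | tert-butyl (S)-1,2,3-trimethoxy-4-oxocyclopent-2-ene-1-carboxylate | CC(C)(C)OC(=O)[C@@]1(OC)C(OC)=C(OC)C(=O)C1
F8 | step 10 | (S)-1,2,3-trimethoxy-4-oxocyclopent-2-ene-1-carboxylic acid | OC(=O)[C@@]1(OC)C(OC)=C(OC)C(=O)C1
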